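**Assumption:** methyl hydrogen (R)-3-methylglutarate is bought as a chiral-pool reagent of ≥98% ee. Target configuration read from the SMILES: C2 (bearing CH2OAc) = S, C3 (bearing CH3) = R.

## Retrosynthetic overview

1. Target ⇐ O-benzyl monoacetate (hydrogenolysis) ⇐ diacetate (selective aryl-acetate cleavage) ⇐ phenol/primary alcohol.
2. C2 stereocentre and the C2–CH2(guaiacyl) bond ⇐ new enamine-catalysed 1,6-addition of an (R)-3-methyl-4-arylbutanal to a transient vanillyl p-quinone methide, then NaBH4.
3. (R)-Aldehyde ⇐ methyl ester (DIBAL) ⇐ Fe-catalysed decarboxylative arylation of the NHPI ester of methyl hydrogen (R)-3-methylglutarate (C3 from the chiral pool) with a syringyl zinc reagent.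
4. Quinone methide precursor ⇐ vanillyl alcohol + p-toluenesulfinate.
5. No rings are formed; both arenes are bought intact (4-bromo-2,6-dimethoxyphenol, vanillyl alcohol).

## Route

**Step 1**
Reactants: 1, 4-bromo-2,6-dimethoxyphenol
Product: 2, 2-(benzyloxy)-5-bromo-1,3-dimethoxybenzene
Conditions: BnBr, K2CO3, DMF, 60 °C
Reagents that add atoms: benzyl bromide, BrCc1ccccc1
Why: Williamson ether synthesis (SN2 of the phenoxide on benzyl bromide); the benzyl ether survives organometallics and hydride and is removed by hydrogenolysis at the end.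

**Step 2**
Reactants: 3, methyl hydrogen (R)-3-methylglutarate [(R)-5-methoxy-3-methyl-5-oxopentanoic acid]
Product: 4, 1-(1,3-dioxoisoindolin-2-yl) 5-methyl (S)-3-methylpentanedioate (redox-active ester; same spatial arrangement as 3, the descriptor changes only through CIP priorities)
Conditions: N-hydroxyphthalimide, DIC, DMAP (cat.), CH2Cl2, rt
Reagents that add atoms: N-hydroxyphthalimide, ON1C(=O)c2ccccc2C1=O
Why: Steglich-type carbodiimide esterification of the free acid; the stereocentre is β to both carbonyls and is not touched.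

**Step 3**
Reactants: 2, 2-(benzyloxy)-5-bromo-1,3-dimethoxybenzene; 4, the NHPI ester
Product: 5, methyl (R)-4-[4-(benzyloxy)-3,5-dimethoxyphenyl]-3-methylbutanoate
Conditions: 2, n-BuLi, THF, −78 °C; ZnCl2; then 4, Fe(acac)3 (10 mol%), dppBz (12 mol%), THF/toluene, rt
Reagents that add atoms: none
Why: Decarboxylative Negishi-type coupling of a redox-active ester: single-electron reduction by low-valent aryl-iron releases CO2 and phthalimide, and the primary alkyl radical is captured by aryl-iron. The stereocentre is β to the radical and unaffected, and the methyl ester tolerates the arylzinc.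

**Step 4**
Reactants: 5, methyl (R)-4-[4-(benzyloxy)-3,5-dimethoxyphenyl]-3-methylbutanoate
Product: 6, (R)-4-[4-(benzyloxy)-3,5-dimethoxyphenyl]-3-methylbutanal
Conditions: DIBAL-H (1.1 equiv), CH2Cl2, −78 °C; Rochelle salt work-up
Reagents that add atoms: none
Why: DIBAL partial reduction of a methyl ester; the tetrahedral aluminium hemiacetal is stable at −78 °C and gives the aldehyde on work-up.

**Step 5**
Reactants: 7, vanillyl alcohol (4-hydroxy-3-methoxybenzyl alcohol)
Product: 8, 2-methoxy-4-[(4-methylphenyl)sulfonylmethyl]phenol (vanillyl p-tolyl sulfone)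
Conditions: TolSO2Na, HCO2H/H2O, rt
Reagents that add atoms: sodium p-toluenesulfinate, Cc1ccc(cc1)S(=O)[O-].[Na+]
Why: SN1 substitution: acid ionises the electron-rich benzylic alcohol to the p-hydroxybenzyl cation (protonated quinone methide), which is S-alkylated by sulfinate to give a bench-stable quinone methide precursor.

**Step 6 (key step)**
Reactants: 6, the (R)-aldehyde; 8, vanillyl p-tolyl sulfone (1.5 equiv, added in portions)
Product: 9, (2S,3R)-4-[4-(benzyloxy)-3,5-dimethoxyphenyl]-2-[(4-hydroxy-3-methoxyphenyl)methyl]-3-methylbutanal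
Conditions: (S)-α,α-diphenylprolinol TMS ether (20 mol%), NaHCO3, CH2Cl2/H2O, 0 °C → rt; not isolated
Reagents that add atoms: none
Why: Proposed new method: enamine-catalysed asymmetric α-(4-hydroxybenzyl)ation of an aldehyde by a transient, δ-unsubstituted p-quinone methide. Mild base reversibly eliminates sulfinate from the phenoxide of 8, so 2-methoxy-4-methylenecyclohexa-2,5-dienone stays at a low steady-state concentration. The E-anti enamine of 6 adds through its Si face to the exocyclic CH2 (the Re face is blocked by the CPh2OTMS group), setting C2 as S under catalyst control; re-aromatisation makes C–C formation irreversible and hydrolysis releases 9 with a free phenol. The closest known reactions are enamine 1,6-additions of aldehydes to isolable δ-aryl-2,6-di-tert-butyl p-quinone methides, base-triggered release of o-quinone methides from 2-(sulfonylmethyl)phenols, and SN1-type enamine alkylations with stabilised benzylic cations.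

**Step 7**
Reactants: 9, the (2S,3R)-aldehyde (crude, same pot)
Product: 10, (2S,3R)-4-[4-(benzyloxy)-3,5-dimethoxyphenyl]-2-[(4-hydroxy-3-methoxyphenyl)methyl]-3-methylbutan-1-ol
Conditions: NaBH4, MeOH, 0 °C; minor C2 epimer removed by chromatography
Reagents that add atoms: none
Why: Borohydride 1,2-reduction done immediately removes the epimerisable α-stereocentre problem; nothing else in the molecule is reducible.

**Step 8**
Reactants: 10, the phenol/primary alcohol
Product: 11, (2S,3R)-2-[(4-acetoxy-3-methoxyphenyl)methyl]-4-[4-(benzyloxy)-3,5-dimethoxyphenyl]-3-methylbutyl acetate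
Conditions: Ac2O, pyridine, DMAP (cat.), CH2Cl2, rt
Reagents that add atoms: acetic anhydride, CC(=O)OC(C)=O
Why: DMAP-catalysed acylation of both hydroxyls; exhaustive acetylation avoids having to acylate the alcohol selectively in the presence of the phenol.

**Step 9**
Reactants: 11, the diacetate
Product: 12, (2S,3R)-4-[4-(benzyloxy)-3,5-dimethoxyphenyl]-2-[(4-hydroxy-3-methoxyphenyl)methyl]-3-methylbutyl acetate
Conditions: NH4OAc, MeOH/H2O (4:1), rt
Reagents that add atoms: none
Why: Chemoselective solvolysis of the aryl acetate: the phenoxide is a far better leaving group than an alkoxide, so the primary alkyl acetate is untouched under these near-neutral conditions.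

**Step 10**
Reactants: 12, the O-benzyl monoacetate
Product: 13, (2S,3R)-4-(4-hydroxy-3,5-dimethoxyphenyl)-2-[(4-hydroxy-3-methoxyphenyl)methyl]-3-methylbutyl acetate (target, CID53359578)
Conditions: H2 (1 atm), 10% Pd/C, EtOAc, rt
Reagents that add atoms: none
Why: Catalytic hydrogenolysis of the benzyl aryl ether under neutral conditions; the alkyl acetate, aryl methyl ethers and both stereocentres are inert.

## Compound list

1 | 4-bromo-2,6-dimethoxyphenol | COc1cc(Br)cc(OC)c1O | starting material
2 | 2-(benzyloxy)-5-bromo-1,3-dimethoxybenzene | COc1cc(Br)cc(OC)c1OCc1ccccc1 | intermediate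
3 | methyl hydrogen (R)-3-methylglutarate | COC(=O)C[C@H](C)CC(=O)O | starting material
4 | 1-(1,3-dioxoisoindolin-2-yl) 5-methyl (S)-3-methylpentanedioate | COC(=O)C[C@H](C)CC(=O)ON1C(=O)c2ccccc2C1=O | intermediate
5 | methyl (R)-4-[4-(benzyloxy)-3,5-dimethoxyphenyl]-3-methylbutanoate | COC(=O)C[C@H](C)Cc1cc(OC)c(OCc2ccccc2)c(OC)c1 | intermediate
6 | (R)-4-[4-(benzyloxy)-3,5-dimethoxyphenyl]-3-methylbutanal | O=CC[C@H](C)Cc1cc(OC)c(OCc2ccccc2)c(OC)c1 | intermediate
7 | vanillyl alcohol | COc1cc(CO)ccc1O | starting material
8 | 2-methoxy-4-[(4-methylphenyl)sulfonylmethyl]phenol | COc1cc(CS(=O)(=O)c2ccc(C)cc2)ccc1O | intermediate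
9 | (2S,3R)-4-[4-(benzyloxy)-3,5-dimethoxyphenyl]-2-[(4-hydroxy-3-methoxyphenyl)methyl]-3-methylbutanal | COc1cc(C[C@H](C=O)[C@H](C)Cc2cc(OC)c(OCc3ccccc3)c(OC)c2)ccc1O | intermediate
10 | (2S,3R)-4-[4-(benzyloxy)-3,5-dimethoxyphenyl]-2-[(4-hydroxy-3-methoxyphenyl)methyl]-3-methylbutan-1-ol | COc1cc(C[C@H](CO)[C@H](C)Cc2cc(OC)c(OCc3ccccc3)c(OC)c2)ccc1O | intermediate
11 | (2S,3R)-2-[(4-acetoxy-3-methoxyphenyl)methyl]-4-[4-(benzyloxy)-3,5-dimethoxyphenyl]-3-methylbutyl acetate | COc1cc(C[C@H](COC(C)=O)[C@H](C)Cc2cc(OC)c(OCc3ccccc3)c(OC)c2)ccc1OC(C)=O | intermediate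
12 | (2S,3R)-4-[4-(benzyloxy)-3,5-dimethoxyphenyl]-2-[(4-hydroxy-3-methoxyphenyl)methyl]-3-methylbutyl acetate | COc1cc(C[C@H](COC(C)=O)[C@H](C)Cc2cc(OC)c(OCc3ccccc3)c(OC)c2)ccc1O | intermediate
13 | (2S,3R)-4-(4-hydroxy-3,5-dimethoxyphenyl)-2-[(4-hydroxy-3-methoxyphenyl)methyl]-3-methylbutyl acetate | COc1cc(C[C@H](COC(C)=O)[C@H](C)Cc2cc(OC)c(O)c(OC)c2)ccc1O | target

## Summary

Total steps: 10. Longest linear sequence: 8 steps (3 → 4 → 5 → 6 → 9 → 10 → 11 → 12 → 13; the branch from 1 is equally long).

Steps most likely to fail, with fallbacks: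

1. **Step 6 (proposed new quinone methide α-benzylation).** Risks are N-alkylation of the amine catalyst by the unhindered quinone methide, quinone methide oligomerisation, and a mismatched dr with the β-stereocentre. Fallback, known chemistry: hydrolyse 5 to the acid and attach (S)-4-benzyloxazolidin-2-one. Evans alkylation (NaHMDS, −78 °C, 4-(benzyloxy)-3-methoxybenzyl bromide) sets C2 as S. LiBH4 cleavage, Ac2O/pyridine and H2/Pd-C (removing both benzyl ethers) then give 13.
2. **Step 3 (Fe-catalysed decarboxylative arylation of a primary redox-active ester).** Risks are radical reduction or dimerisation and low conversion with the electron-rich arylzinc. Fallback: set C3 by asymmetric hydrogenation instead. Negishi coupling of (4-benzyloxy-3,5-dimethoxybenzyl)zinc chloride with (Z)-3-iodobut-2-en-1-ol (from 2-butyn-1-ol, Red-Al then I2) gives the (Z)-allylic alcohol. Ru(OAc)2[(R)-BINAP]/H2 gives the (R)-alcohol, which is oxidised to 6.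
3. **Step 9 (chemoselective aryl-acetate cleavage).** The risk is partial loss or slow methanolysis of the primary acetate. Fallback: skip the diacetate and acylate only the aliphatic hydroxyl of 10 with immobilised Candida antarctica lipase B and vinyl acetate (phenols are not acylated), then hydrogenolyse as in Step 10.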